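Late in the oak run, at 10.0 h, target had sunk to 17.7 % while substrate had climbed to 82.9 %. You asked for a quick number, with the hunch that more catalyst would bring the target back.

| setting | oak | larch | flask |
|---|---|---|---|
| substrate | 0.38 M | 0.38 M | 0.38 M |
| partner | 0.266 M | 0.266 M | 0.266 M |
| protic impurity | 0.19 M | 0.19 M | 0.190 M |
| catalyst | 0.76 mM | 0.76 mM | 0.76 mM |
| temperature | 90 °C | 85 °C | 90 °C |
| remark | the very flask that is asked about, followed so far | run made earlier |  |
| time |  |  | 10 h |

| run | time / h | target / % | substrate / % |
|---|---|---|---|
| oak | 0.833 | 33.8 | 67.8 |
| oak | 1.33 | 32.0 | 68.7 |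
| oak | 2.00 | 29.9 | 73.5 |
| oak | 4.00 | 23.5 | 76.9 |
| oak | 6.00 | 20.3 | 80.6 |
| oak | 10.0 | 17.7 | 82.9 |
| larch | 0.833 | 36.4 | 64.2 |
| larch | 1.33 | 33.4 | 66.8 |
| larch | 2.00 | 33.0 | 68.2 |
| larch | 4.00 | 27.0 | 74.4 |
| larch | 6.00 | 25.8 | 76.3 |
| larch | 10.0 | 18.7 | 79.1 |

(scatter of a reading: 1 percentage point)

- epsilon: change nothing and wait 3.0 h more
- zeta: at 10 h take out 90 % of the target then present, then wait 3.0 h
- gamma: at 10 h raise the temperature by 10 K, then wait 3.0 h
- delta: at 10 h add partner, 100 % of the amount charged, then wait 3.0 h
- eta: at 10 h add catalyst, 100 % of the amount charged, then wait 3.0 h

- removed target is counted in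
- the earlier runs were read with a standard deviation of 1 percentage point
- additions bring no volume worth counting

1. target, in percent of the substrate first charged, at 10 h
2. the remedy with the largest gain of target, or "none" below 2 percentage points (epsilon / zeta / gamma / delta / eta / none)
3. target present, with what was taken out counted in, in percent of the substrate first charged, after zeta
4. target present, with what was taken out counted in, in percent of the substrate first charged, after delta

Your flask is oak itself, so for "now" I took that last reading, with its scatter of 1 percentage point. Target and substrate there summed to 101 %, so I read the target as returning to substrate.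

For the options I supposed that the impurity destroys partner one for one. Dividing the rate at which the impurity consumes partner by the rate of impurity loss then gives one, and time drops out. Free partner plus partner bound in target, minus impurity left, therefore keeps its charged value, the surplus D, the partner charge less the impurity charge: 0.0760 M. That is 20.0 % of the substrate charged and less than the substrate, so partner is the limiting reagent.

Delta lifts D to 0.342 M, more than before. Epsilon, gamma and eta leave D unchanged, as does zeta with the removed target counted in. So I chose delta over your catalyst. D singled out delta but did not size its gain.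

The forecast read the runs as “a fast exothermic equilibrium”. It gave 17.6 % at 10 h, against my 17.7 %, and named delta as best, with 21.5 % after zeta and 48 % after delta.

The flask gave 17.2 % at 10 h. Delta gained the most, 30 points, reaching 47.5 %, and zeta reached 22.1 %.

    substrate + partner + catalyst ⇌ target + catalyst, rate k1*[substrate]*[partner]*[catalyst] forward; the back reaction follows from the equilibrium constant (K = 5.44 /M, k = 545 /M²/min, Ea = 52.0 kJ/mol, ΔH = −13.0 kJ/mol)
    partner + protic impurity → quenched reagent (k = 0.0560 /M/min, Ea = 84.0 kJ/mol)
    (constants at 90 °C)

In this flask at 10 h, partner stood at 14.3 % of its charge and impurity at 14.5 % of its charge, which with the target makes D 0.0760 M. A partner charge of 0.217 M or 0.310 M, other charges held, moves "now" by 5 points from this flask's value, and a run there would leave the forecast's 17.6 % about that far off. The neighbour charged with 1.1 M of partner has D of 0.910 M. At 10 h its impurity stood at 0 % and its partner at 56.1 % of its charge, so free and bound partner came to 0.910 M, with target at 77.1 %.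

The runs stem from a simulated flask for substances that don't exist; scatter was added.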